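Atoms are numbered along the target SMILES, oxygens counted. Everything rests on cutting the C13–C23 bond: C23 is the bridgehead flanked by the C24 and C26 carbonyls of ring A, 1,3-related to C10, and C13 is the ring B/ring C fusion carbon next to C14. Forward, zerovalent palladium converts the C10 side chain of a dearomatised acylphloroglucinol into a π-allyl unit (C13, C14, terminal CH2) that the prenylated C23 enolate captures at C13. One operation closes ring B, sets C13 and C23, and leaves isopropenyl and prenyl poised for ring C. The precursor is a cyclohexadienone carrying methyl and an (E)-4-(methoxycarbonyloxy)-3-methylbut-2-enyl chain on (S)-C10 and prenyl on C23.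

Key step: step 5

Remarks on the chemistry (one line each):
- Ring A = C7–C8–C10–C26–C23–C24, ring B = C10–C12–C13–C23–C26, ring C = C13–C14–C17–C22–C23; C3 is the stereocentre of the 2-methylbutanoyl group. Atom labels in the text follow the SMILES numbering and are independent of the locants inside systematic names.
- Enolised β-triketones are drawn as one tautomer; names and CIP descriptors refer to the tautomer drawn. In 11 the name locant 3 (atom C17) is R, in 12 and 13 it is S: the spatial arrangement is the same, only the CIP ranking changes.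
- The C10 side chain is brought in from 2-methyl-2-vinyloxirane, which has a single ionisable allylic C–O bond and leaves a hydroxyl that palladium does not ionise, so the chain has one constitution and the precursor can be isolated before the bridging step.
- The enantiomer of the chiral ligand in step 3 that favours 8 over its C10 epimer is assigned from the first run. Because C3 is fixed from the start, a wrong C10 configuration is a diastereomer, removable by chromatography at 8 or 10.
- (R)-2-Methylbutanoic acid is taken as purchasable in high enantiomeric purity.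
- Co(salen-tBu,tBu)Cl = chloro[N,N′-bis(3,5-di-tert-butylsalicylidene)cyclohexane-1,2-diaminato]cobalt, a trivalent cobalt complex.

Step 1
Reactants: 1 (R)-2-methylbutanoic acid; 2 2-methylphloroglucinol
Product: 4 (2R)-2-methyl-1-(2,4,6-trihydroxy-3-methylphenyl)butan-1-one, via (R)-2-methylbutanoyl chloride 3 (not isolated)
Conditions: (COCl)2, DMF (cat.), CH2Cl2, 0 °C → rt; then 2, AlCl3 (3.5 equiv), CH2Cl2/PhNO2, 0 °C → rt; 1 M HCl work-up
Reagents that add atoms: none
Why: Friedel–Crafts acylation of an electron-rich triol whose two free ring positions are equivalent, so a single aryl ketone is expected; no stereocentre is created, and making and using the acid chloride without base at or below room temperature should keep C3, which comes from 1, from epimerising through a ketene or enol.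

Step 2
Reactants: 4 (2R)-2-methyl-1-(2,4,6-trihydroxy-3-methylphenyl)butan-1-one; 5 prenyl bromide
Product: 6 (2R)-2-methyl-1-[2,4,6-trihydroxy-3-methyl-5-(3-methylbut-2-en-1-yl)phenyl]butan-1-one
Conditions: 5 (1.0 equiv), KOH (1 M aq.), 0 °C; then HCl to pH 2
Reagents that add atoms: prenyl bromide (5), CC(C)=CCBr
Why: C-alkylation of the ambident phloroglucinolate at its only unsubstituted ring carbon (the standard C-prenylation of acylphloroglucinols in aqueous alkali, where solvation of the oxygens favours attack through carbon); no stereocentre is formed, and C3 is safe because its ketone is part of a vinylogous carboxylate under these conditions.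

Step 3
Reactants: 6 (2R)-2-methyl-1-[2,4,6-trihydroxy-3-methyl-5-(3-methylbut-2-en-1-yl)phenyl]butan-1-one; 7 2-methyl-2-vinyloxirane (isoprene monoxide; racemic)
Product: 8 (6S)-3,5-dihydroxy-6-[(2E)-4-hydroxy-3-methylbut-2-en-1-yl]-6-methyl-4-[(2R)-2-methylbutanoyl]-2-(3-methylbut-2-en-1-yl)cyclohexa-2,4-dien-1-one
Conditions: 7 (1.05 equiv), Pd2(dba)3·CHCl3 (2.5 mol %), trans-N,N′-bis[2-(diphenylphosphino)benzoyl]cyclohexane-1,2-diamine (7.5 mol %, the enantiomer that gives (S)-C10), CH2Cl2, 0 °C → rt
Reagents that add atoms: 2-methyl-2-vinyloxirane (7), CC1(C=C)CO1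
Why: Tsuji–Trost allylic alkylation with a vinyl epoxide, run as an asymmetric dearomatising alkylation of a phenol: zerovalent palladium opens 7 at its allylic C–O bond (erasing the epoxide stereocentre), the alkoxide so formed deprotonates 6, and the phenoxide attacks the unsubstituted terminus of the π-allyl unit through C10, the less hindered of its two alkylated ring carbons (methyl against prenyl; attack at the tertiary terminus would have to join two fully substituted carbons), to give the (E)-1,4-adduct, the chiral pocket of the ligand selecting the face of C10 and so setting its (S) configuration, while the allylic hydroxyl that results is not ionised by this catalyst at room temperature, so 8 can be isolated.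

Step 4
Reactants: 8 (6S)-3,5-dihydroxy-6-[(2E)-4-hydroxy-3-methylbut-2-en-1-yl]-6-methyl-4-[(2R)-2-methylbutanoyl]-2-(3-methylbut-2-en-1-yl)cyclohexa-2,4-dien-1-one
Product: 9 (6S)-3,5-dihydroxy-6-[(2E)-4-(methoxycarbonyloxy)-3-methylbut-2-en-1-yl]-6-methyl-4-[(2R)-2-methylbutanoyl]-2-(3-methylbut-2-en-1-yl)cyclohexa-2,4-dien-1-one
Conditions: ClCO2Me (2.5 equiv), pyridine, CH2Cl2, 0 °C; then MeOH, aq. NaHCO3, rt
Reagents that add atoms: methyl chloroformate, COC(=O)Cl
Why: Acylation of the primary allylic alcohol with a chloroformate to its methyl carbonate; an enol carbonate formed in passing on the acidic triketone is a vinylogous mixed anhydride that the bicarbonate–methanol treatment returns to the enol while the alkyl carbonate is kept, and no stereocentre is touched.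

Step 5
Reactants: 9 (6S)-3,5-dihydroxy-6-[(2E)-4-(methoxycarbonyloxy)-3-methylbut-2-en-1-yl]-6-methyl-4-[(2R)-2-methylbutanoyl]-2-(3-methylbut-2-en-1-yl)cyclohexa-2,4-dien-1-one
Product: 10 (1S,5S,7S)-4-hydroxy-5-methyl-3-[(2R)-2-methylbutanoyl]-1-(3-methylbut-2-en-1-yl)-7-(prop-1-en-2-yl)bicyclo[3.2.1]oct-3-ene-2,8-dione
Conditions: Pd(PPh3)4 (10 mol %), THF, rt → 50 °C
Reagents that add atoms: none
Why: Zerovalent palladium ionises the allylic methyl carbonate with loss of CO2 to a π-allyl complex spanning the terminal CH2, C14 and C13, and the methoxide released deprotonates the vinylogous acid so that the enolate carbon C23 attacks C13 on the face opposite palladium, an intramolecular Tsuji–Trost alkylation of a cyclic 1,3-dicarbonyl of the kind known to give bridged bicyclic ketones. Ring B (C10–C12–C13–C23–C26) closes in the 5-exo mode with respect to the allyl unit, which stays outside the ring as the isopropenyl group, whereas closure at the terminal CH2 would need a seven-membered bridge containing a cis alkene. C23 is controlled by C10, because the two-carbon tether can span ring A only cis and the enolate is therefore alkylated on the face that carries the C12 chain. C13 is set in the same transition state, in which the allyl–palladium unit should lie over C22 and away from the three-carbon bridge C8–C7–C24 with its acyl group, placing the isopropenyl group on the C26 side of ring B (syn to C22) as the cis fusion of ring C requires; the alkene geometry of 9 is not critical because the syn and anti π-allyl forms interconvert. The step needs carbon over oxygen alkylation and C23 over C7: ring closure through O9 or O27 (also five-membered) and alkylation at the acyl-bearing C7 are reversible under palladium because the triketonate is a good leaving group, so material should drain to the C23-alkylated product, whose remaining acyl-β-diketone stays enolised.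

Step 6
Reactants: 10 (1S,5S,7S)-4-hydroxy-5-methyl-3-[(2R)-2-methylbutanoyl]-1-(3-methylbut-2-en-1-yl)-7-(prop-1-en-2-yl)bicyclo[3.2.1]oct-3-ene-2,8-dione
Product: 11 (1S,3R,5S,7S)-8-hydroxy-4,4,7-trimethyl-9-[(2R)-2-methylbutanoyl]-3-(prop-1-en-2-yl)tricyclo[5.3.1.0^{1,5}]undec-8-ene-10,11-dione
Conditions: Co(salen-tBu,tBu)Cl (5 mol %), PhSiH3 (10 mol %), degassed benzene, argon, rt; chromatography to remove the C17 epimer
Reagents that add atoms: none
Why: Redox-neutral cycloisomerisation of a 1,6-diene by metal-hydride hydrogen-atom transfer: the cobalt hydride delivers a hydrogen atom to the CH2 of the 1,1-disubstituted isopropenyl group (more reactive than the trisubstituted prenyl alkene), the tertiary C14 radical closes ring C by 5-exo-trig attack on C17 of the prenyl group held cis to it (the cis ring fusion is the only one within reach), and the tertiary C18 radical returns a methyl hydrogen to divalent cobalt to leave the new isopropenyl group; C17 is set under substrate control in the cyclisation with no strong facial bias foreseen, so both C17 epimers are expected and the one with C18 cis to C12 is separated by chromatography.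

Step 7
Reactants: 11 (1S,3R,5S,7S)-8-hydroxy-4,4,7-trimethyl-9-[(2R)-2-methylbutanoyl]-3-(prop-1-en-2-yl)tricyclo[5.3.1.0^{1,5}]undec-8-ene-10,11-dione
Product: 13 CNP0207052.1 [(1S,3S,5S,7S)-8-hydroxy-3-(2-hydroxypropan-2-yl)-4,4,7-trimethyl-9-[(2R)-2-methylbutanoyl]tricyclo[5.3.1.0^{1,5}]undec-8-ene-10,11-dione], via C18 hydroperoxide 12 (not isolated)
Conditions: Co(acac)2 (20 mol %), PhSiH3 (2.5 equiv), O2 (1 atm), THF/i-PrOH, 0 °C → rt; then PPh3
Reagents that add atoms: dioxygen, O=O
Why: Mukaiyama hydration: hydrogen-atom transfer from a cobalt hydride to the CH2 of the isopropenyl group gives the tertiary C18 radical, which is captured by O2 with Markovnikov regiochemistry, and PPh3 reduces the resulting hydroperoxide 12 to the tertiary alcohol; no stereocentre is formed or disturbed, and the only other C=C bond, the chelated push–pull enol C7=C8, does not accept a hydrogen atom.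

Compound list
1 | (R)-2-methylbutanoic acid | CC[C@@H](C)C(=O)O | starting material
2 | 2-methylphloroglucinol (2-methylbenzene-1,3,5-triol) | Cc1c(O)cc(O)cc1O | starting material
3 | (R)-2-methylbutanoyl chloride | CC[C@@H](C)C(=O)Cl | intermediate (not isolated)
4 | (2R)-2-methyl-1-(2,4,6-trihydroxy-3-methylphenyl)butan-1-one | CC[C@@H](C)C(=O)c1c(O)cc(O)c(C)c1O | intermediate
5 | prenyl bromide (1-bromo-3-methylbut-2-ene) | CC(C)=CCBr | starting material
6 | (2R)-2-methyl-1-[2,4,6-trihydroxy-3-methyl-5-(3-methylbut-2-en-1-yl)phenyl]butan-1-one | CC[C@@H](C)C(=O)c1c(O)c(C)c(O)c(CC=C(C)C)c1O | intermediate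
7 | 2-methyl-2-vinyloxirane (isoprene monoxide; racemic) | CC1(C=C)CO1 | starting material
8 | (6S)-3,5-dihydroxy-6-[(2E)-4-hydroxy-3-methylbut-2-en-1-yl]-6-methyl-4-[(2R)-2-methylbutanoyl]-2-(3-methylbut-2-en-1-yl)cyclohexa-2,4-dien-1-one | CC[C@@H](C)C(=O)C1=C(O)[C@](C)(C/C=C(\C)CO)C(=O)C(CC=C(C)C)=C1O | intermediate
9 | (6S)-3,5-dihydroxy-6-[(2E)-4-(methoxycarbonyloxy)-3-methylbut-2-en-1-yl]-6-methyl-4-[(2R)-2-methylbutanoyl]-2-(3-methylbut-2-en-1-yl)cyclohexa-2,4-dien-1-one | CC[C@@H](C)C(=O)C1=C(O)[C@](C)(C/C=C(\C)COC(=O)OC)C(=O)C(CC=C(C)C)=C1O | intermediate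
10 | (1S,5S,7S)-4-hydroxy-5-methyl-3-[(2R)-2-methylbutanoyl]-1-(3-methylbut-2-en-1-yl)-7-(prop-1-en-2-yl)bicyclo[3.2.1]oct-3-ene-2,8-dione | CC[C@@H](C)C(=O)C1=C(O)[C@]2(C)C[C@@H](C(C)=C)[C@](CC=C(C)C)(C1=O)C2=O | intermediate
11 | (1S,3R,5S,7S)-8-hydroxy-4,4,7-trimethyl-9-[(2R)-2-methylbutanoyl]-3-(prop-1-en-2-yl)tricyclo[5.3.1.0^{1,5}]undec-8-ene-10,11-dione | CC[C@@H](C)C(=O)C1=C(O)[C@]2(C)C[C@H]3C(C)(C)[C@@H](C(C)=C)C[C@@]3(C1=O)C2=O | intermediate
12 | (1S,3S,5S,7S)-3-(2-hydroperoxypropan-2-yl)-8-hydroxy-4,4,7-trimethyl-9-[(2R)-2-methylbutanoyl]tricyclo[5.3.1.0^{1,5}]undec-8-ene-10,11-dione | CC[C@@H](C)C(=O)C1=C(O)[C@]2(C)C[C@H]3C(C)(C)[C@@H](C(C)(C)OO)C[C@@]3(C1=O)C2=O | intermediate (not isolated)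
13 | CNP0207052.1, (1S,3S,5S,7S)-8-hydroxy-3-(2-hydroxypropan-2-yl)-4,4,7-trimethyl-9-[(2R)-2-methylbutanoyl]tricyclo[5.3.1.0^{1,5}]undec-8-ene-10,11-dione | CC[C@@H](C)C(=O)C1=C(O)[C@]2(C)C[C@H]3C(C)(C)[C@@H](C(C)(C)O)C[C@@]3(C1=O)C2=O | target

Total step count: 7. Longest linear sequence: 7 steps (1 and 2 → 4 → 6 → 8 → 9 → 10 → 11 → 13).

Steps most likely to fail

Step 5 (ring B closure). The ring may close through oxygen (O9 or O27) and stay there instead of draining to carbon. The allyl unit may close with the isopropenyl group turned toward the three-carbon bridge, an orientation that cannot go on to a cis-fused ring C. Palladium may also cleave the C10–C12 bond again with re-aromatisation. Fallback: from 6, a dearomatising C10 prenylation with methyl 3-methylbut-2-en-1-yl carbonate under the catalyst system used for 8 (ligand enantiomer chosen for the (6S) product) should give (6S)-3,5-dihydroxy-6-methyl-4-[(2R)-2-methylbutanoyl]-2,6-bis(3-methylbut-2-en-1-yl)cyclohexa-2,4-dien-1-one F1. Oxidation of F1 with Mn(OAc)3·2H2O and Cu(OAc)2·H2O in AcOH generates the C23 radical, which closes ring B (C23 to C13) and then ring C (C14 to C17) in two 5-exo cyclisations; divalent copper converts the C18 radical into the isopropenyl group. This oxidative radical cyclisation of a 1,3-dicarbonyl onto two prenyl groups comes back to the route at 11.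

Step 3 (dearomatising allylation). Alkylation may take place at the prenyl-bearing C23 instead of C10, facial discrimination at C10 may be poor, the epoxide may open 1,2 instead of 1,4, and a second allylation of the product may occur. Fallback: from 4, ring bromination with NBS (MeCN, 0 °C) at the only free carbon gives (2R)-1-(3-bromo-2,4,6-trihydroxy-5-methylphenyl)-2-methylbutan-1-one F2, in which C10 is the only alkyl-bearing ring carbon. The palladium-catalysed opening of 7, with whichever ligand enantiomer sets (S)-C10, then leads to (6S)-2-bromo-3,5-dihydroxy-6-[(2E)-4-hydroxy-3-methylbut-2-en-1-yl]-6-methyl-4-[(2R)-2-methylbutanoyl]cyclohexa-2,4-dien-1-one F3. Zn in AcOH removes the bromine of this 2-bromo-1,3-dione to give (6S)-3,5-dihydroxy-6-[(2E)-4-hydroxy-3-methylbut-2-en-1-yl]-6-methyl-4-[(2R)-2-methylbutanoyl]cyclohexa-2,4-dien-1-one F4. C-prenylation of its free 1,3-dicarbonyl carbon with 5 (KOH aq., 0 °C) comes back to the route at 8.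

Step 6 (ring C closure). The new isopropenyl group may re-enter the hydrogen-atom-transfer cycle and isomerise to the tetrasubstituted alkene with loss of C17. Hydrogen-atom transfer may start at the prenyl group, facial selectivity at C17 may be poor, and the chelating triketone may tie up the cobalt catalyst. Fallback: from 10, ring closure and oxygenation are run in one flask under aerobic hydrogen-atom-transfer conditions (Fe(acac)3, PhSiH3, EtOH, air admitted slowly so that 5-exo closure precedes oxygen capture, then PPh3). The C18 radical is then trapped irreversibly by O2 instead of returning hydrogen to the metal, and the sequence passes through hydroperoxide 12 and comes back to the route at 13 without 11. No compound outside the list is made (entry F0).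

Further compounds
F1 | step 5 | (6S)-3,5-dihydroxy-6-methyl-4-[(2R)-2-methylbutanoyl]-2,6-bis(3-methylbut-2-en-1-yl)cyclohexa-2,4-dien-1-one | CC[C@@H](C)C(=O)C1=C(O)[C@](C)(CC=C(C)C)C(=O)C(CC=C(C)C)=C1O
F2 | step 3 | (2R)-1-(3-bromo-2,4,6-trihydroxy-5-methylphenyl)-2-methylbutan-1-one | CC[C@@H](C)C(=O)c1c(O)c(C)c(O)c(Br)c1O
F3 | step 3 | (6S)-2-bromo-3,5-dihydroxy-6-[(2E)-4-hydroxy-3-methylbut-2-en-1-yl]-6-methyl-4-[(2R)-2-methylbutanoyl]cyclohexa-2,4-dien-1-one | CC[C@@H](C)C(=O)C1=C(O)[C@](C)(C/C=C(\C)CO)C(=O)C(Br)=C1O
F4 | step 3 | (6S)-3,5-dihydroxy-6-[(2E)-4-hydroxy-3-methylbut-2-en-1-yl]-6-methyl-4-[(2R)-2-methylbutanoyl]cyclohexa-2,4-dien-1-one | CC[C@@H](C)C(=O)C1=C(O)[C@](C)(C/C=C(\C)CO)C(=O)C=C1O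
F0 | step 6 | none | none
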